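**Remarks before the route**

- Locants C1–C11 in the discussion are guaiane locants (cyclopentenone C1–C5, C3 ketone, C4=C5; seven-membered ring C1, C5, C6, C7, C8, C9, C10). Systematic names carry their own locants.
- Assumption: the C4 epimers of 20 and 21 need not be separated, because C4 becomes trigonal in 22; both compounds are drawn as the epimer expected to predominate in a non-polar solvent (methyl turned towards the seven-membered ring, chlorine syn to H5).

## Structural features

The target is a guaiane-type hydroazulene: a 2-methylcyclopent-2-enone (C1–C5, ketone at C3, tetrasubstituted C4=C5) fused through C1 and C5 to a cycloheptane (C1, C5, C6, C7, C8, C9, C10). The seven-membered ring carries a methyl group on C10, a propanoate on C8 and, on C7, the carbon C11 of a 2-acetoxypropan-2-yl group. There are four stereocentres in two adjacent pairs, C1/C10 and C7/C8, linked across the C9 methylene. H1, the C10 methyl, the C8 oxygen and the C7 side chain all lie on the same face of the seven-membered ring (1R,7S,8R,10S). The fragile points are the tertiary acetate (hard to form, easy to ionise or eliminate), the neighbouring secondary ester (1,3-acyl transfer to the C11 oxygen) and the C1 hydrogen, which is γ to the enone and could epimerise through a dienolate. The real difficulty is stereocontrol on a flexible seven-membered ring: C1 must be set relative to C10 on one side and C7 relative to C8 on the other, while the tetrasubstituted enone is built. The key step uses the fact that C3, C4 and the fusion pair C1/C5 can come from a ketene added across the C1=C5 bond of a cycloheptadiene: the cyclobutanone (C1, C3, C4, C5) fixes C1 beside the existing C10 methyl, a later one-carbon insertion supplies C2, and the chlorine on C4 becomes the C4=C5 double bond. The second diene bond, C6=C7, is kept as the handle from which C7 is set last, under control of C8.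

## Logic of the disconnections

**26 ⇒ 25 ⇒ 24.** The two acyl C–O bonds are cut, the tertiary acetate first and the secondary propanoate second. This postpones both esters until no organometallic, hydride or base-mediated step remains. The forward demand is chemoselective acylation of the secondary C8 hydroxyl in the presence of the tertiary C11 hydroxyl, then a non-ionising acetylation of the tertiary alcohol.

**24 ⇒ 23.** Both O–H bonds are traced back to silyl ethers (O–Si). The bulky silyl ether on the C8 oxygen is kept until C7 is set, because its bulk is what differentiates the faces of C6=C7. The forward step only has to remove two silyl groups without base.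

**23 ⇒ 22.** The C6–H and C7–H bonds are cut to give a C6=C7 double bond. This removes the C7 stereocentre and leaves a linear dienone. The forward hydrogenation must reduce the γ,δ-bond and not the tetrasubstituted enone bond, and must deliver hydrogen anti to the C8 oxygen.

**22 ⇒ 21.** The C4=C5 double bond is traced to H–C5 and Cl–C4. This turns the enone into an α-chloro ketone, the retron of a halo-ketene cycloadduct. The forward step must eliminate HCl toward C5 (or reach the same conjugated isomer by prototropy).

**21 ⇒ 20.** The C1–C2 and C2–C3 bonds are cut and C2 is excised, contracting the cyclopentanone to a cyclobutanone. The forward one-carbon insertion by a diazoalkane must occur between C3 and the non-halogenated carbon C1, with retention at C1.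

**20 ⇒ 17 + 19 (19 from 18).** The C4–C5 and C1–C3 bonds are cut. This is the strategic simplification: a bicycle with three new stereocentres falls to a monocyclic diene and a two-carbon ketene. The forward cycloaddition must choose C1=C5 over C6=C7, bond the ketene carbonyl carbon to C1, and approach the face opposite the C10 methyl and the C8 silyloxy group.

**17 ⇒ 16.** The C1=C5 double bond is cut by a ring-closing metathesis transform, giving an acyclic triene. The forward step must close on the terminal CH2 of the diene and leave the internal trisubstituted bond alone.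

**16 ⇒ 15 ⇒ 14.** The O–Si bond at C8 and then the C8–H bond are cut. C8 is thus created by reagent-controlled reduction of a ketone, not by weak 1,3-induction from C10. The forward reduction needs a catalyst that reads the branched dienyl group as the large substituent.

**14 ⇒ 13 + 12 (13 from 6).** The C7–C8 bond is cut between a dienyl anion at C7 and an acyl cation at C8. Acylation with an N-methoxy-N-methylamide reaches the ketone directly and saves an alcohol oxidation. The forward step needs a configurationally stable 2-metallated diene in which the vinyl group is cis to the metal, since only that geometry can later close the ring.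

**6 ⇒ 5 ⇒ 4 ⇒ 3 ⇒ 1 + 2.** The O–Si bond, the C7–I bond, the C7–Sn/C6–H pair and finally the sp–sp2 bond C5–C6 are cut. The metal must sit on the alkyne carbon next to the carbinol, with hydrogen added anti. An oxygen-bound aluminium hydride followed by iodine would place the halogen on the remote alkyne carbon and would later attach the C8 chain to C6, so a hydroxyl-directed trans-hydrostannation is used instead.

**12 ⇒ 11 ⇒ 10 ⇒ 9 + 8 (9 from 7).** The amide C–N bond, the C10–C1 bond (vinyl to the β-carbon of a crotonyl imide) and the imide N–acyl bond are cut. A thermal [3,3] rearrangement of an achiral allyl vinyl ether would create C10 only as a racemate. The centre is therefore set by auxiliary-controlled conjugate addition, and the auxiliary is released in the amide-forming step.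

## Other disconnections considered

**Alternative 1:** The cut is the C1–C5 bond, with the C5–C10 bond of a decalin restored. In the forward direction the cross-conjugated cyclohexadienone A2 is irradiated in aqueous acetic acid. β,β-Bonding forms C1–C5, the cyclopropane bond C5–C10 opens, and water is captured at C10, giving the hydroazulenone A1.
- In favour: one step turns a six–six skeleton into the five–seven enone with C4=C5 already in place. C1 is fixed stereospecifically by the quaternary C10 of A2. C7 and C8 can be set on a conformationally defined cyclohexane, which is better than setting C7 on a cycloheptene as in the chosen plan. No ketene or diazoalkane is needed, and both esters are already present in A1.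
- Against: A1 carries a tertiary hydroxyl on C10 that the target lacks, on the face where the target has its methyl group. It would have to be removed with net inversion (dehydration and hydrogenation, or radical deoxygenation), so C10 is created a second time under weak control. A2 needs the C10 methyl trans to the C7 side chain, a demanding decalin to assemble with its C8 and C11 oxygens. The tertiary acetate must survive acidic photolysis.
- Comparison: on structure the alternative is the better plan for C1, C7 and C8 and the worse one for C10. On mechanism a stereospecific rearrangement replaces a cycloaddition that depends on facial selection. On step economy the end game after A1 would be about as long as the six steps after 20, but the route to A2 is unlikely to be shorter than the ten steps to 17.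

**Alternative 2:** The cuts are C6–C7 and C9–C10. In the forward direction a dirhodium tetracarboxylate such as Rh2(OAc)4 decomposes the vinyldiazo ester A5. The carbenoid cyclopropanates the methylene group of the diene A4 anti to its methyl group, and the cis-divinylcyclopropane undergoes a boat Cope rearrangement to the bicycle A3.
- In favour: the seven-membered ring and two C–C bonds form in one catalytic, convergent step. C10 follows stereospecifically from the (E)-ethylidene geometry and the C4 centre of A4. The C8 oxygen and a C7 carboxyl group (the precursor of C11) arrive exactly where they are needed. In convergence this is better than the chosen plan, and a stabilised diazo ester is easier to handle than diazomethane.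
- Against: A3 has its ring double bond at C1=C5 and both C7 and C8 trigonal, so three of the four stereocentres remain to be set after the key step. C1 would be set by a protonation during enone transposition, C8 and C7 by reductions of a β-oxygenated ester system. The ester must then take two methyl groups beside a β-oxygen, which invites retro-aldol cleavage or elimination. A4 is a geometrically defined, dimerisation-prone diene whose stereocentre is later erased.
- Comparison: on structure it fixes one centre where the chosen plan fixes C10, C8 and C1 by the end of its key step. On mechanism its one centre is fixed more rigorously (stereospecific Cope) than any centre of the chosen plan. On step economy the gain in convergence is likely to be spent on the corrections after A3, so it is at best equal.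

**Alternative 3:** The cut is C5–C6. In the forward direction Ni(cyclam)(ClO4)2 is reduced at the cathode from divalent nickel to monovalent nickel. This turns the primary iodide A7 into a C6 radical, which adds 7-exo-trig to the enone β-carbon C5. The α-keto radical is then reduced and protonated to give the cis-fused ketone A6.
- In favour: all four stereocentres and both esters are in place before the ring is closed. The cis ring fusion is dictated by the tether on C1. Two electrophilic carbons are joined without tin hydride, under ester-tolerant conditions. No stereocentre has to be created on a flexible seven-membered ring and no late protecting-group steps remain; on these points it is better than the chosen plan.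
- Against: a 7-exo radical closure is slow compared with premature reduction of the radical or intramolecular hydrogen transfer. The radical is primary but sits beside the congested C7. A6 lacks the C4=C5 bond, which must be reintroduced regioselectively toward C4. A7 is an acyclic chain with a stereotriad (C7, C8, C10) plus the ring centre C1, and its synthesis would be long.
- Comparison: on structure the ring is closed last, not early. On mechanism a kinetically marginal radical cyclisation stands against two well-behaved ring-forming steps (metathesis and cycloaddition). On step economy two steps after A6 beat the six after 20, but the route to A7 is expected to cost more than is saved.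

Key step: step 11

## Route

**Step 1**
Reactants: 1 2-methylbut-3-yn-2-ol; 2 bromoethene (vinyl bromide)
Product: 3 2-methylhex-5-en-3-yn-2-ol
Conditions: PdCl2(PPh3)2 (cat.), CuI (cat.), i-Pr2NH, THF, 0 °C → rt
Reagents that add atoms: none
Why: Sonogashira coupling of a terminal alkyne with a vinyl halide; the copper acetylide transmetalates to the vinylpalladium bromide and reductive elimination gives the enyne, the free tertiary alcohol being tolerated.

**Step 2**
Reactants: 3 2-methylhex-5-en-3-yn-2-ol
Product: 5 (3Z)-3-iodo-2-methylhexa-3,5-dien-2-ol, via dienylstannane 4 (not isolated)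
Conditions: Bu3SnH, [Cp*RuCl]4 (cat.), CH2Cl2, rt; then I2, 0 °C
Reagents that add atoms: tributyltin hydride, CCCC[SnH](CCCC)CCCC (its tin stays only in 4); iodine, II
Why: Ruthenium-catalysed hydroxyl-directed trans-hydrostannation; the carbinol OH, hydrogen-bonded to the chloride on ruthenium, steers tin to the alkyne carbon next to the carbinol while hydrogen is delivered anti, so the vinyl group ends up cis to tin. Iododestannylation then proceeds with retention, and the conjugated alkene should not be touched by this alkyne-selective catalyst.

**Step 3**
Reactants: 5 (3Z)-3-iodo-2-methylhexa-3,5-dien-2-ol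
Product: 6 triethyl{[(3Z)-3-iodo-2-methylhexa-3,5-dien-2-yl]oxy}silane
Conditions: Et3SiOTf, 2,6-lutidine, CH2Cl2, −78 → 0 °C
Reagents that add atoms: triethylsilyl trifluoromethanesulfonate, CC[Si](CC)(CC)OS(=O)(=O)C(F)(F)F
Why: O-silylation of a tertiary alcohol with a silyl triflate and a hindered base; this removes the acidic proton before halogen–lithium exchange and avoids acid that could ionise the tertiary allylic position.

**Step 4**
Reactants: 7 4-benzyl-1,3-oxazolidin-2-one (enantiomer giving 3S in step 5); 8 (2E)-but-2-enoyl chloride
Product: 10 4-benzyl-3-[(2E)-but-2-enoyl]-1,3-oxazolidin-2-one, via lithiated oxazolidinone 9 (not isolated)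
Conditions: n-BuLi, THF, −78 °C; then 8, −78 → 0 °C
Reagents that add atoms: butyllithium, [Li]CCCC (its lithium stays only in 9)
Why: N-acylation of the lithium salt of an oxazolidinone with an acid chloride; at low temperature the anion acylates cleanly without deconjugation of the crotonyl group.

**Step 5**
Reactants: 10 4-benzyl-3-[(2E)-but-2-enoyl]-1,3-oxazolidin-2-one
Product: 11 4-benzyl-3-[(3S)-3-methylpent-4-enoyl]-1,3-oxazolidin-2-one
Conditions: CH2=CHMgBr, CuBr·SMe2, THF, −78 → −20 °C; aq NH4Cl
Reagents that add atoms: vinylmagnesium bromide, C=C[Mg]Br
Why: Copper-mediated conjugate addition to the magnesium-chelated syn-s-cis N-enoyl imide; the vinyl group adds to the β-carbon on the face away from the benzyl group, the auxiliary enantiomer being chosen to give the (3S) centre that becomes C10, and the minor diastereomer can be removed at this stage.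

**Step 6**
Reactants: 11 4-benzyl-3-[(3S)-3-methylpent-4-enoyl]-1,3-oxazolidin-2-one
Product: 12 (3S)-N-methoxy-N,3-dimethylpent-4-enamide
Conditions: MeNH(OMe)·HCl, AlMe3, CH2Cl2, 0 °C → rt
Reagents that add atoms: N,O-dimethylhydroxylamine hydrochloride, CNOC.Cl
Why: Aminolysis of the imide by an aluminium amide (Weinreb amide formation); the reagent attacks the exocyclic carbonyl and releases the auxiliary 7 for recovery, and the β-stereocentre cannot epimerise.

**Step 7**
Reactants: 6 triethyl{[(3Z)-3-iodo-2-methylhexa-3,5-dien-2-yl]oxy}silane; 12 (3S)-N-methoxy-N,3-dimethylpent-4-enamide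
Product: 14 (3Z,7S)-7-methyl-4-[2-(triethylsilyloxy)propan-2-yl]nona-1,3,8-trien-5-one, via dienyllithium 13 (not isolated)
Conditions: t-BuLi (2 equiv), Et2O, −78 °C; then 12, −78 → −30 °C; aq NH4Cl
Reagents that add atoms: tert-butyllithium, [Li]C(C)(C)C (its lithium stays only in 13)
Why: Iodine–lithium exchange is much faster than addition of t-BuLi to the diene and retains the alkene geometry; the vinyllithium then acylates the N-methoxy-N-methylamide (Weinreb ketone synthesis) through a chelated tetrahedral intermediate that stops at the ketone, so the C7–C8 bond is made at the ketone oxidation level.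

**Step 8**
Reactants: 14 (3Z,7S)-7-methyl-4-[2-(triethylsilyloxy)propan-2-yl]nona-1,3,8-trien-5-one
Product: 15 (3E,5R,7S)-7-methyl-4-[2-(triethylsilyloxy)propan-2-yl]nona-1,3,8-trien-5-ol
Conditions: (S)-2-methyl-CBS-oxazaborolidine, catecholborane, toluene, −78 → −40 °C
Reagents that add atoms: none
Why: Corey–Bakshi–Shibata reduction; the ketone binds the oxazaborolidine with the branched dienyl group as the large substituent, and hydride from the coordinated borane should give the (5R) alcohol (future C8) under reagent control, independent of the remote methyl centre. Catecholborane at low temperature leaves the alkenes untouched, and the change from 3Z to 3E is only a change of priorities.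

**Step 9**
Reactants: 15 (3E,5R,7S)-7-methyl-4-[2-(triethylsilyloxy)propan-2-yl]nona-1,3,8-trien-5-ol
Product: 16 tert-butyl(dimethyl){[(3E,5R,7S)-7-methyl-4-[2-(triethylsilyloxy)propan-2-yl]nona-1,3,8-trien-5-yl]oxy}silane
Conditions: t-BuMe2SiOTf, 2,6-lutidine, CH2Cl2, −78 → 0 °C
Reagents that add atoms: tert-butyldimethylsilyl trifluoromethanesulfonate, CC(C)(C)[Si](C)(C)OS(=O)(=O)C(F)(F)F
Why: Silylation of a hindered secondary allylic alcohol with a silyl triflate; the bulky ether prevents alcohol-induced isomerisation during metathesis and later shields one face of the ring.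

**Step 10**
Reactants: 16 tert-butyl(dimethyl){[(3E,5R,7S)-7-methyl-4-[2-(triethylsilyloxy)propan-2-yl]nona-1,3,8-trien-5-yl]oxy}silane
Product: 17 tert-butyl(dimethyl){[(1R,6S)-6-methyl-2-[2-(triethylsilyloxy)propan-2-yl]cyclohepta-2,4-dien-1-yl]oxy}silane
Conditions: second-generation Grubbs catalyst RuCl2(H2IMes)(PCy3)(=CHPh) (cat.), CH2Cl2 (dilute), 40 °C
Reagents that add atoms: none
Why: Ring-closing metathesis; the catalyst should load on the isolated monosubstituted vinyl group and close onto the terminal CH2 of the diene, releasing ethene and forming the cis C1=C5 bond of the seven-membered ring. The internal trisubstituted diene bond is too hindered to compete.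

**Step 11**
Reactants: 17 tert-butyl(dimethyl){[(1R,6S)-6-methyl-2-[2-(triethylsilyloxy)propan-2-yl]cyclohepta-2,4-dien-1-yl]oxy}silane; 18 2-chloropropanoyl chloride (racemic)
Product: 20 (1S,4R,6S,7R,9R)-4-{[tert-butyl(dimethyl)silyl]oxy}-9-chloro-6,9-dimethyl-3-[2-(triethylsilyloxy)propan-2-yl]bicyclo[5.2.0]non-2-en-8-one, via chloro(methyl)ketene 19 (not isolated)
Conditions: 18 (slow addition, excess), Et3N, hexane, 25 → 60 °C
Reagents that add atoms: none
Why: Et3N dehydrochlorinates 18 to the ketene 19, which is trapped as it forms by the cisoid diene of 17 in a concerted but asynchronous [π2s+π2a] cycloaddition: the electrophilic ketene carbonyl carbon (C3) bonds first to the unsubstituted diene terminus C1, the developing positive charge is allylic over C5–C6–C7 with a tertiary end at C7, and it collapses onto the chloro(methyl) carbon to form C4–C5. The closest known reaction type is the [2+2] addition of chloro(alkyl)ketenes and dichloroketene to cyclopentadiene, cycloheptadienes and cycloheptatrienes. The four-membered ring (C1, C3, C4, C5) closes by cycloaddition, suprafacially on the alkene, so the ring fusion is necessarily cis. C1 and C5 (7R and 1S in the name of 20) are set together by the face of attack, which should be the face opposite both the C10 methyl and the C8 silyloxy group. C4 (9R) is set by the orientation of the ketene, the larger methyl group turning toward the ring in a non-polar solvent, and is of no consequence later. The step needs site selectivity (C1=C5, not C6=C7), orientation (carbonyl carbon to C1) and facial selectivity. These are secured by the fully substituted, shielded C7 terminus, by the better-stabilised allyl cation from attack at C1, and by having both ring substituents on one face. Slow addition of 18 keeps the concentration of 19 low and suppresses its dimerisation, and the silyl ethers are inert to the amine hydrochloride formed.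

**Step 12**
Reactants: 20 (the bicyclo[5.2.0]nonenone of step 11)
Product: 21 (3R,3aR,6R,8S,8aR)-6-{[tert-butyl(dimethyl)silyl]oxy}-3-chloro-3,8-dimethyl-5-[2-(triethylsilyloxy)propan-2-yl]-3,3a,6,7,8,8a-hexahydroazulen-2(1H)-one
Conditions: CH2N2, Et2O–MeOH, 0 °C
Reagents that add atoms: diazomethane, C=[N+]=[N-]
Why: Diazomethane homologation of an α-chlorocyclobutanone (Tiffeneau–Demjanov-type ring expansion); addition to the strained, chlorine-activated carbonyl is followed by 1,2-shift of the non-halogenated α-carbon C1 with retention and loss of N2, which places C2 between C1 and C3. The chlorocyclopentanone formed is far less reactive, so a second insertion should not compete.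

**Step 13**
Reactants: 21 (the chlorohydroazulenone of step 12)
Product: 22 (6R,8S,8aR)-6-{[tert-butyl(dimethyl)silyl]oxy}-3,8-dimethyl-5-[2-(triethylsilyloxy)propan-2-yl]-6,7,8,8a-tetrahydroazulen-2(1H)-one
Conditions: LiBr, Li2CO3, DMF, 90 °C
Reagents that add atoms: none
Why: Dehydrochlorination of a tertiary α-chloro ketone by lithium halide and carbonate in DMF; in the major epimer the chlorine is syn to H5, so elimination is expected after bromide exchange with inversion at C4, or toward the methyl group followed by prototropic shift into the ring. Either path ends at the thermodynamically favoured linear dienone, and the C4 and C5 stereocentres disappear.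

**Step 14**
Reactants: 22 (the dienone of step 13)
Product: 23 (5S,6R,8S,8aR)-6-{[tert-butyl(dimethyl)silyl]oxy}-3,8-dimethyl-5-[2-(triethylsilyloxy)propan-2-yl]-4,5,6,7,8,8a-hexahydroazulen-2(1H)-one
Conditions: H2 (1 atm), Pd/C, EtOAc, rt
Reagents that add atoms: none
Why: Heterogeneous catalytic hydrogenation; the trisubstituted γ,δ-bond C6=C7 should be reduced in preference to the tetrasubstituted enone bond, and hydrogen should add to the face opposite the C8 silyloxy group, which allylic 1,2-strain with the C7 side chain forces into a pseudoaxial position. This gives the (5S) centre (C7) with the side chain cis to the C8 oxygen.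

**Step 15**
Reactants: 23 (the enone of step 14)
Product: 24 (5S,6R,8S,8aR)-6-hydroxy-5-(2-hydroxypropan-2-yl)-3,8-dimethyl-4,5,6,7,8,8a-hexahydroazulen-2(1H)-one
Conditions: HF·pyridine, pyridine, THF, 0 °C → rt
Reagents that add atoms: none
Why: Fluoride-driven cleavage of both silyl ethers through Si–F bond formation; the buffered acidic medium avoids base that could epimerise C1 through the dienolate.

**Step 16**
Reactants: 24 (the diol of step 15)
Product: 25 (5S,6R,8S,8aR)-5-(2-hydroxypropan-2-yl)-3,8-dimethyl-2-oxo-1,2,4,5,6,7,8,8a-octahydroazulen-6-yl propanoate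
Conditions: (EtCO)2O (1.1 equiv), pyridine, DMAP (cat.), CH2Cl2, 0 °C
Reagents that add atoms: propanoic anhydride, CCC(=O)OC(=O)CC
Why: DMAP-catalysed acylation; the secondary C8 hydroxyl should react far faster than the hindered tertiary C11 hydroxyl, so a slight excess of anhydride at 0 °C should give the monoester.

**Step 17**
Reactants: 25 (the hydroxy propanoate of step 16)
Product: 26 (5S,6R,8S,8aR)-5-(2-acetoxypropan-2-yl)-3,8-dimethyl-2-oxo-1,2,4,5,6,7,8,8a-octahydroazulen-6-yl propanoate (target)
Conditions: Ac2O, Et3N, DMAP, CH2Cl2, 40 °C
Reagents that add atoms: acetic anhydride, CC(=O)OC(C)=O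
Why: Nucleophile-catalysed acetylation of a tertiary alcohol through the N-acetylpyridinium ion; the non-acidic conditions avoid ionisation of the tertiary centre, and the enone and the propanoate are inert.

## Compound list

1 | 2-methylbut-3-yn-2-ol | CC(C)(O)C#C | starting material
2 | bromoethene (vinyl bromide) | C=CBr | starting material
3 | 2-methylhex-5-en-3-yn-2-ol | CC(C)(O)C#CC=C | intermediate
4 | (3Z)-2-methyl-3-(tributylstannyl)hexa-3,5-dien-2-ol | C=C/C=C(\[Sn](CCCC)(CCCC)CCCC)C(C)(C)O | intermediate (not isolated)
5 | (3Z)-3-iodo-2-methylhexa-3,5-dien-2-ol | C=C/C=C(\I)C(C)(C)O | intermediate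
6 | triethyl{[(3Z)-3-iodo-2-methylhexa-3,5-dien-2-yl]oxy}silane | C=C/C=C(\I)C(C)(C)O[Si](CC)(CC)CC | intermediate
7 | 4-benzyl-1,3-oxazolidin-2-one (one enantiomer; the SMILES of 7 and 9–11 omit its configuration) | O=C1NC(Cc2ccccc2)CO1 | starting material
8 | (2E)-but-2-enoyl chloride | C/C=C/C(Cl)=O | starting material
9 | lithium 4-benzyl-2-oxo-1,3-oxazolidin-3-ide | [Li]N1C(Cc2ccccc2)COC1=O | intermediate (not isolated)
10 | 4-benzyl-3-[(2E)-but-2-enoyl]-1,3-oxazolidin-2-one | C/C=C/C(=O)N1C(Cc2ccccc2)COC1=O | intermediate
11 | 4-benzyl-3-[(3S)-3-methylpent-4-enoyl]-1,3-oxazolidin-2-one | C=C[C@@H](C)CC(=O)N1C(Cc2ccccc2)COC1=O | intermediate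
12 | (3S)-N-methoxy-N,3-dimethylpent-4-enamide | C=C[C@@H](C)CC(=O)N(C)OC | intermediate
13 | [(3E)-2-methyl-2-(triethylsilyloxy)hexa-3,5-dien-3-yl]lithium (vinyl group cis to lithium) | [Li]/C(=C\C=C)C(C)(C)O[Si](CC)(CC)CC | intermediate (not isolated)
14 | (3Z,7S)-7-methyl-4-[2-(triethylsilyloxy)propan-2-yl]nona-1,3,8-trien-5-one | C=C/C=C(\C(=O)C[C@H](C)C=C)C(C)(C)O[Si](CC)(CC)CC | intermediate
15 | (3E,5R,7S)-7-methyl-4-[2-(triethylsilyloxy)propan-2-yl]nona-1,3,8-trien-5-ol | C=C/C=C(\[C@H](O)C[C@H](C)C=C)C(C)(C)O[Si](CC)(CC)CC | intermediate
16 | tert-butyl(dimethyl){[(3E,5R,7S)-7-methyl-4-[2-(triethylsilyloxy)propan-2-yl]nona-1,3,8-trien-5-yl]oxy}silane | C=C/C=C(\[C@H](O[Si](C)(C)C(C)(C)C)C[C@H](C)C=C)C(C)(C)O[Si](CC)(CC)CC | intermediate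
17 | tert-butyl(dimethyl){[(1R,6S)-6-methyl-2-[2-(triethylsilyloxy)propan-2-yl]cyclohepta-2,4-dien-1-yl]oxy}silane | CC(C)(C)[Si](C)(C)O[C@@H]1C[C@H](C)C=CC=C1C(C)(C)O[Si](CC)(CC)CC | intermediate
18 | 2-chloropropanoyl chloride (racemic) | CC(Cl)C(Cl)=O | starting material
19 | chloro(methyl)ketene (2-chloroprop-1-en-1-one) | CC(Cl)=C=O | intermediate (not isolated)
20 | (1S,4R,6S,7R,9R)-4-{[tert-butyl(dimethyl)silyl]oxy}-9-chloro-6,9-dimethyl-3-[2-(triethylsilyloxy)propan-2-yl]bicyclo[5.2.0]non-2-en-8-one | CC(C)(C)[Si](C)(C)O[C@@H]1C[C@H](C)[C@H]2C(=O)[C@](C)(Cl)[C@H]2C=C1C(C)(C)O[Si](CC)(CC)CC | intermediate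
21 | (3R,3aR,6R,8S,8aR)-6-{[tert-butyl(dimethyl)silyl]oxy}-3-chloro-3,8-dimethyl-5-[2-(triethylsilyloxy)propan-2-yl]-3,3a,6,7,8,8a-hexahydroazulen-2(1H)-one | CC(C)(C)[Si](C)(C)O[C@@H]1C[C@H](C)[C@H]2CC(=O)[C@](C)(Cl)[C@H]2C=C1C(C)(C)O[Si](CC)(CC)CC | intermediate
22 | (6R,8S,8aR)-6-{[tert-butyl(dimethyl)silyl]oxy}-3,8-dimethyl-5-[2-(triethylsilyloxy)propan-2-yl]-6,7,8,8a-tetrahydroazulen-2(1H)-one | CC(C)(C)[Si](C)(C)O[C@@H]1C[C@H](C)[C@H]2CC(=O)C(C)=C2C=C1C(C)(C)O[Si](CC)(CC)CC | intermediate
23 | (5S,6R,8S,8aR)-6-{[tert-butyl(dimethyl)silyl]oxy}-3,8-dimethyl-5-[2-(triethylsilyloxy)propan-2-yl]-4,5,6,7,8,8a-hexahydroazulen-2(1H)-one | CC(C)(C)[Si](C)(C)O[C@@H]1C[C@H](C)[C@H]2CC(=O)C(C)=C2C[C@@H]1C(C)(C)O[Si](CC)(CC)CC | intermediate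
24 | (5S,6R,8S,8aR)-6-hydroxy-5-(2-hydroxypropan-2-yl)-3,8-dimethyl-4,5,6,7,8,8a-hexahydroazulen-2(1H)-one | O[C@@H]1C[C@H](C)[C@H]2CC(=O)C(C)=C2C[C@@H]1C(C)(C)O | intermediate
25 | (5S,6R,8S,8aR)-5-(2-hydroxypropan-2-yl)-3,8-dimethyl-2-oxo-1,2,4,5,6,7,8,8a-octahydroazulen-6-yl propanoate | CCC(=O)O[C@@H]1C[C@H](C)[C@H]2CC(=O)C(C)=C2C[C@@H]1C(C)(C)O | intermediate
26 | (5S,6R,8S,8aR)-5-(2-acetoxypropan-2-yl)-3,8-dimethyl-2-oxo-1,2,4,5,6,7,8,8a-octahydroazulen-6-yl propanoate | CCC(=O)O[C@@H]1C[C@H](C)[C@H]2CC(=O)C(C)=C2C[C@@H]1C(C)(C)OC(C)=O | target

## Step count and least certain steps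

Total: 17 steps. Longest linear sequence: 14 steps (steps 1–3 and 7–17; the branch through steps 4–6 and 7–17 is equally long).

**Step 11 (key step).**
- Risk: oligomerisation of the disubstituted ketene 19 may outrun its capture by a diene whose reacting face is flanked by ring substituents, and facial discrimination may be incomplete because the seven-membered ring is flexible and the C10 methyl may sit pseudoequatorial.
- Fallback, from 17 back to 22: the smaller and more electrophilic dichloroketene (dichloroacetyl chloride, Et3N, hexane) should give the 9,9-dichlorobicyclo[5.2.0]nonenone F1. Diazomethane should expand it to the 3,3-dichlorohydroazulenone F2. Loss of HCl (LiCl, Li2CO3, DMF), now always possible anti to H5, should give the 3-chlorodienone F3. Suzuki–Miyaura methylation (trimethylboroxine, Pd(OAc)2, SPhos, K3PO4) then returns to 22.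

**Step 14.**
- Risk: incomplete site and facial selectivity, that is, slow uptake at the hindered C6=C7 bond, migration of a double bond on palladium, or delivery of hydrogen from the silyloxy face, because both faces of a flexible ring are partly encumbered.
- Fallback, from 22 back to 24: selective cleavage of the more labile triethylsilyl ether (pyridinium p-toluenesulfonate, MeOH, 0 °C) should give the C11 carbinol F4. Homogeneous hydrogenation with [Ir(cod)(PCy3)(py)]PF6 in CH2Cl2, in which the free carbinol anchors the catalyst beside C6=C7 while the C8 silyl ether still blocks the lower face, should give the saturated carbinol F5. HF·pyridine then removes the remaining silyl group to give 24.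

**Step 13.**
- Risk: stalling of the elimination because the major C4 epimer has no hydrogen anti to chlorine at C5, or diversion to a non-conjugated exocyclic isomer or to Favorskii-type ring contraction under more forcing basic conditions.
- Fallback, from 21 back to 22: reductive silylation (Zn, Me3SiCl, THF) should give regiospecifically the C3–C4 trimethylsilyl enol ether F6, and Saegusa–Ito oxidation with Pd(OAc)2 in MeCN should give 22.

**Step 7.**
- Risk: migration of the triethylsilyl group from oxygen to the lithiated carbon, addition of t-BuLi to the diene, or enolisation of 12 by the hindered vinyllithium; the cis-dienone 14 may also equilibrate with a 2H-pyran valence isomer if stored.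
- Fallback, from 6 and 12 back to 14: reduction of 12 with i-Bu2AlH should give (3S)-3-methylpent-4-enal F7. Nozaki–Hiyama–Kishi coupling of 6 with F7 (CrCl2, NiCl2 (cat.), DMF) should give the dienyl carbinol F8 as a mixture of C5 epimers. Dess–Martin oxidation then gives 14, which is reduced at once as in step 8.

**Step 2.**
- Risk: erosion of regiocontrol, with tin delivered to the remote alkyne carbon, or involvement of the conjugated alkene (isomerisation, hydrostannation of the diene product), since the substrate is both tertiary and an enyne.
- Fallback, from 1 and 2 back to 4: palladium-catalysed syn-distannylation of 1 (Bu3SnSnBu3, Pd(PPh3)4, THF, 60 °C) should give (3Z)-2-methyl-3,4-bis(tributylstannyl)but-3-en-2-ol F9. Site-selective Stille coupling of its unhindered terminal tin with 2 (PdCl2(MeCN)2, DMF) should give 4 with the vinyl group cis to the remaining tin, and iodination as in step 2 gives 5.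

## Further compounds

F1 | step 11 | (1S,4R,6S,7R)-4-{[tert-butyl(dimethyl)silyl]oxy}-9,9-dichloro-6-methyl-3-[2-(triethylsilyloxy)propan-2-yl]bicyclo[5.2.0]non-2-en-8-one | CC(C)(C)[Si](C)(C)O[C@@H]1C[C@H](C)[C@H]2C(=O)C(Cl)(Cl)[C@H]2C=C1C(C)(C)O[Si](CC)(CC)CC
F2 | step 11 | (3aR,6R,8S,8aR)-6-{[tert-butyl(dimethyl)silyl]oxy}-3,3-dichloro-8-methyl-5-[2-(triethylsilyloxy)propan-2-yl]-3,3a,6,7,8,8a-hexahydroazulen-2(1H)-one | CC(C)(C)[Si](C)(C)O[C@@H]1C[C@H](C)[C@H]2CC(=O)C(Cl)(Cl)[C@H]2C=C1C(C)(C)O[Si](CC)(CC)CC
F3 | step 11 | (6R,8S,8aR)-6-{[tert-butyl(dimethyl)silyl]oxy}-3-chloro-8-methyl-5-[2-(triethylsilyloxy)propan-2-yl]-6,7,8,8a-tetrahydroazulen-2(1H)-one | CC(C)(C)[Si](C)(C)O[C@@H]1C[C@H](C)[C@H]2CC(=O)C(Cl)=C2C=C1C(C)(C)O[Si](CC)(CC)CC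
F4 | step 14 | (6R,8S,8aR)-6-{[tert-butyl(dimethyl)silyl]oxy}-5-(2-hydroxypropan-2-yl)-3,8-dimethyl-6,7,8,8a-tetrahydroazulen-2(1H)-one | CC(C)(C)[Si](C)(C)O[C@@H]1C[C@H](C)[C@H]2CC(=O)C(C)=C2C=C1C(C)(C)O
F5 | step 14 | (5S,6R,8S,8aR)-6-{[tert-butyl(dimethyl)silyl]oxy}-5-(2-hydroxypropan-2-yl)-3,8-dimethyl-4,5,6,7,8,8a-hexahydroazulen-2(1H)-one | CC(C)(C)[Si](C)(C)O[C@@H]1C[C@H](C)[C@H]2CC(=O)C(C)=C2C[C@@H]1C(C)(C)O
F6 | step 13 | (3aR,6R,8S,8aR)-6-{[tert-butyl(dimethyl)silyl]oxy}-3,8-dimethyl-5-[2-(triethylsilyloxy)propan-2-yl]-2-(trimethylsilyloxy)-1,3a,6,7,8,8a-hexahydroazulene | CC(C)(C)[Si](C)(C)O[C@@H]1C[C@H](C)[C@H]2CC(O[Si](C)(C)C)=C(C)[C@H]2C=C1C(C)(C)O[Si](CC)(CC)CC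
F7 | step 7 | (3S)-3-methylpent-4-enal | C=C[C@@H](C)CC=O
F8 | step 7 | (3E,7S)-7-methyl-4-[2-(triethylsilyloxy)propan-2-yl]nona-1,3,8-trien-5-ol, mixture of C5 epimers | C=C/C=C(\C(O)C[C@H](C)C=C)C(C)(C)O[Si](CC)(CC)CC
F9 | step 2 | (3Z)-2-methyl-3,4-bis(tributylstannyl)but-3-en-2-ol | CC(C)(O)/C([Sn](CCCC)(CCCC)CCCC)=C/[Sn](CCCC)(CCCC)CCCC
A1 | alternative 1 | 10-hydroxy-8-propanoyloxy-11-acetoxyguai-4-en-3-one | CCC(=O)O[C@@H]1C[C@@](O)(C)[C@H]2CC(=O)C(C)=C2C[C@@H]1C(C)(C)OC(C)=O
A2 | alternative 1 | 8-propanoyloxy-11-acetoxyeudesma-1,4-dien-3-one with the C10 methyl trans to the C7 side chain | CCC(=O)O[C@@H]1C[C@]2(C)C=CC(=O)C(C)=C2C[C@@H]1C(C)(C)OC(C)=O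
A3 | alternative 2 | bicyclic C8 silyl enol ether with C7 methyl ester, C1=C5 alkene, C10 methyl and C3 ethylene ketal | COC(=O)C1=C(O[Si](C)(C)C(C)(C)C)C[C@H](C)C2=C(C1)[C@H](C)C3(OCCO3)C2
A4 | alternative 2 | (6S,8E)-8-ethylidene-6-methyl-7-methylidene-1,4-dioxaspiro[4.4]nonane | C/C=C1\CC2(OCCO2)[C@@H](C)C1=C
A5 | alternative 2 | methyl 3-{[tert-butyl(dimethyl)silyl]oxy}-2-diazobut-3-enoate | COC(=O)C(=[N+]=[N-])C(=C)O[Si](C)(C)C(C)(C)C
A6 | alternative 3 | cis-fused 8-propanoyloxy-11-acetoxyguaian-3-one (4,5-dihydro target) | CCC(=O)O[C@@H]1C[C@H](C)[C@H]2CC(=O)[C@H](C)[C@H]2C[C@@H]1C(C)(C)OC(C)=O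
A7 | alternative 3 | 2-methylcyclopent-2-enone bearing at its C4 (guaiane C1) the C10–C9–C8–C7–C6 chain with C10 methyl, C8 propanoate, C7 acetoxyisopropyl and C6 iodide | CCC(=O)O[C@H](C[C@H](C)[C@H]1CC(=O)C(C)=C1)[C@H](CI)C(C)(C)OC(C)=O
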